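A direct plan would close ring C last, on a flavone, and set C2 afterwards by reduction.
The iodophenol A1 (2-iodo-3,5-bis(methoxymethoxy)phenol) and the aryl alkyne A2 (5-ethynyl-2-methoxy-1,3-diprenylbenzene) would be merged by a palladium-catalysed carbonylative alkynylation–annulation to the flavone A3.
A chiral copper hydride would reduce C2=C3 of A3 to the flavanone A4, and acid would then remove the two MOM groups.
Weak step: the twofold etherification of a threefold-symmetric triol and the mono-iodination that lead to A1 would be statistical, adding length and separations without complexity.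
Weak step: the carbonylative annulation would need carbonyl insertion to outrun direct alkynylation on an electron-rich, doubly ortho-substituted aryl–palladium under pressure, and 6-endo to beat 5-exo closure.
Weak step: the conjugate reduction would have to set C2 on a hindered, electron-rich flavone without over-reduction at C4 or ring opening, and the new centre would then meet hot aqueous acid beside two prenyl groups.

The route rests on the C2–C1′ bond between rings C and B. C2, the only stereocentre, is at once the β-carbon of the vinylogous ester O1–C2=C3–C4=O of a chromone, in which rings A and C are already fused, and the point where ring B is attached. A rhodium-catalysed enantioselective 1,4-addition of the diprenylated arylboronic acid to silyl-protected 5,7-dihydroxychromone would therefore join the two halves and set C2 in one operation. No triol has to be desymmetrised, no carbonylation or late reduction is needed, and the phenols would be freed by buffered fluoride, which spares the prenyl groups and C2.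

Key step: step 5

Assumption: 5,7-dihydroxychromone (1) is taken as a purchasable natural chromone, and the facial sense of the addition is assigned by analogy with cyclic enones; the mirror-image ligand would be used if a test reaction showed the opposite sense.

Prenyl stands for 3-methylbut-2-en-1-yl.

Step 1
Reactants: 1 5,7-dihydroxy-4H-chromen-4-one (5,7-dihydroxychromone)
Product: 2 5,7-bis{[tri(propan-2-yl)silyl]oxy}-4H-chromen-4-one
Conditions: i-Pr3SiOTf (2.5 equiv), 2,6-lutidine (4 equiv), CH2Cl2, 0 °C to rt
Reagents that add atoms: triisopropylsilyl trifluoromethanesulfonate, CC(C)[Si](OS(=O)(=O)C(F)(F)F)(C(C)C)C(C)C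
Why: O-silylation of both phenols, in which the silyl triflate is reactive enough to silylate also the 5-OH that is hydrogen-bonded to C4=O while the hindered base cannot add to C2, and which gives bulky aryl silyl ethers that should survive the aqueous key step and fall to fluoride.

Step 2
Reactants: 3 2,6-dibromoanisole (1,3-dibromo-2-methoxybenzene)
Product: 4 2-(3,5-dibromo-4-methoxyphenyl)-4,4,5,5-tetramethyl-1,3,2-dioxaborolane
Conditions: B2pin2 (0.6 equiv), [Ir(OMe)(cod)]2 (1.5 mol%), 4,4′-di-tert-butyl-2,2′-bipyridine (3 mol%), THF, 80 °C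
Reagents that add atoms: bis(pinacolato)diboron, CC1(C)OB(OC1(C)C)B1OC(C)(C)C(C)(C)O1
Why: Iridium-catalysed aromatic C–H borylation (Ishiyama–Miyaura–Hartwig borylation), which is under steric control so that only C4–H, the one C–H without an ortho substituent, should react, and which tolerates aryl bromides.

Step 3
Reactants: 4 2-(3,5-dibromo-4-methoxyphenyl)-4,4,5,5-tetramethyl-1,3,2-dioxaborolane
Product: 5 2-[4-methoxy-3,5-bis(3-methylbut-2-en-1-yl)phenyl]-4,4,5,5-tetramethyl-1,3,2-dioxaborolane
Conditions: prenylzinc bromide (3.0 equiv, made in the flask from prenyl bromide, Zn dust, LiCl, THF, 0 °C), Pd(OAc)2 (2 mol%), CPhos (4 mol%), THF, rt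
Reagents that add atoms: 1-bromo-3-methylbut-2-ene (prenyl bromide), CC(C)=CCBr
Why: Twofold Negishi coupling of an allylic zinc halide, in which the bulky biarylphosphine makes reductive elimination from the primary η1-allyl terminus of the aryl(prenyl)palladium intermediate fast and so should give the linear prenyl arene, while the pinacol boronate does not transmetalate in the absence of base.

Step 4
Reactants: 5 2-[4-methoxy-3,5-bis(3-methylbut-2-en-1-yl)phenyl]-4,4,5,5-tetramethyl-1,3,2-dioxaborolane
Product: 6 [4-methoxy-3,5-bis(3-methylbut-2-en-1-yl)phenyl]boronic acid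
Conditions: NaIO4 (3 equiv), NH4OAc (3 equiv), acetone/H2O (1:1), rt
Reagents that add atoms: water, O
Why: Oxidative deprotection of a pinacol boronate, in which periodate cleaves the pinacol released at equilibrium (glycol cleavage) and so drives the hydrolysis to the boronic acid under buffered, near-neutral conditions that should not touch the trisubstituted alkenes.

Step 5
Reactants: 2 5,7-bis{[tri(propan-2-yl)silyl]oxy}-4H-chromen-4-one; 6 [4-methoxy-3,5-bis(3-methylbut-2-en-1-yl)phenyl]boronic acid
Product: 7 (2S)-2-[4-methoxy-3,5-bis(3-methylbut-2-en-1-yl)phenyl]-5,7-bis{[tri(propan-2-yl)silyl]oxy}-2,3-dihydro-4H-chromen-4-one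
Conditions: [RhCl(C2H4)2]2 (2.5 mol%), (S)-MeO-F12-BIPHEP [(S)-2,2′-bis{bis(3,4,5-trifluorophenyl)phosphino}-6,6′-dimethoxy-1,1′-biphenyl] (5.5 mol%), aq KOH (10 mol%), 6 (2.0 equiv), toluene/H2O (10:1), 50 °C
Reagents that add atoms: none
Why: The aryl group of 6 passes from boron to a hydroxorhodium complex of the bisphosphine (monovalent rhodium throughout), the arylrhodium species binds C2=C3 of 2 and inserts it with the aryl group going to C2 and rhodium to C3, and water hydrolyses the resulting oxa-π-allyl rhodium enolate to the ketone and the hydroxorhodium complex. The closest known reaction type is the Hayashi–Miyaura asymmetric 1,4-addition of arylboronic acids, which is established for chromones as acceptors with electron-poor biaryl bisphosphines. No ring is closed, since rings A and C are already fused in 2, and the step forms only the C2–C1′ bond to ring B. C2 is set by the ligand, whose (S)-biaryl backbone should leave the Re face of C2 open to the migrating aryl group (the sense that (S)-biaryl bisphosphines show with 2-cyclohexenone), which corresponds to 2S. The step needs 1,4- in place of 1,2-addition and no arylation of the product ketone, which the weakly σ-donating ligand should favour by speeding insertion, and it needs protonation of the rhodium enolate before O1 can be expelled with opening of ring C, which the aqueous, near-neutral medium should secure. The silyl ethers keep the 5-OH/C4=O pair from chelating rhodium and the 7-OH from becoming a deactivating phenoxide, and the trisubstituted prenyl alkenes should not insert into the aryl–rhodium bond.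

Step 6
Reactants: 7 (2S)-2-[4-methoxy-3,5-bis(3-methylbut-2-en-1-yl)phenyl]-5,7-bis{[tri(propan-2-yl)silyl]oxy}-2,3-dihydro-4H-chromen-4-one
Product: 8 (2S)-5,7-dihydroxy-2-[4-methoxy-3,5-bis(3-methylbut-2-en-1-yl)phenyl]-2,3-dihydro-4H-chromen-4-one (4′-O-methylabyssinone V)
Conditions: Bu4NF (2.5 equiv), AcOH (3 equiv), THF, 0 °C
Reagents that add atoms: none
Why: Fluoride-induced cleavage of both aryl silyl ethers through pentacoordinate silicon, buffered with acetic acid so that no phenoxide or enolate is present to open ring C by a retro-oxa-Michael reaction, which should leave C2 and the acid-sensitive prenyl groups untouched.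

Compound list
1 | 5,7-dihydroxy-4H-chromen-4-one | O=c1ccoc2cc(O)cc(O)c12 | starting material
2 | 5,7-bis{[tri(propan-2-yl)silyl]oxy}-4H-chromen-4-one | O=c1ccoc2cc(O[Si](C(C)C)(C(C)C)C(C)C)cc(O[Si](C(C)C)(C(C)C)C(C)C)c12 | intermediate
3 | 2,6-dibromoanisole (1,3-dibromo-2-methoxybenzene) | COc1c(Br)cccc1Br | starting material
4 | 2-(3,5-dibromo-4-methoxyphenyl)-4,4,5,5-tetramethyl-1,3,2-dioxaborolane | COc1c(Br)cc(B2OC(C)(C)C(C)(C)O2)cc1Br | intermediate
5 | 2-[4-methoxy-3,5-bis(3-methylbut-2-en-1-yl)phenyl]-4,4,5,5-tetramethyl-1,3,2-dioxaborolane | COc1c(CC=C(C)C)cc(B2OC(C)(C)C(C)(C)O2)cc1CC=C(C)C | intermediate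
6 | [4-methoxy-3,5-bis(3-methylbut-2-en-1-yl)phenyl]boronic acid | COc1c(CC=C(C)C)cc(B(O)O)cc1CC=C(C)C | intermediate
7 | (2S)-2-[4-methoxy-3,5-bis(3-methylbut-2-en-1-yl)phenyl]-5,7-bis{[tri(propan-2-yl)silyl]oxy}-2,3-dihydro-4H-chromen-4-one | COc1c(CC=C(C)C)cc([C@@H]2CC(=O)c3c(O[Si](C(C)C)(C(C)C)C(C)C)cc(O[Si](C(C)C)(C(C)C)C(C)C)cc3O2)cc1CC=C(C)C | intermediate
8 | (2S)-5,7-dihydroxy-2-[4-methoxy-3,5-bis(3-methylbut-2-en-1-yl)phenyl]-2,3-dihydro-4H-chromen-4-one | COc1c(CC=C(C)C)cc([C@@H]2CC(=O)c3c(O)cc(O)cc3O2)cc1CC=C(C)C | target

Total step count: 6. Longest linear sequence: 5 steps (3 → 4 → 5 → 6 → 7 → 8).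

Steps most likely to fail

1. Step 5. Insertion of the electron-rich, doubly oxygenated chromone into the aryl–rhodium bond may be slower than protodeboronation of the boronic acid, or facial discrimination may be incomplete. The fallback sets out from 2 and 6 and comes back at 7. The addition would be run with the more active achiral complex [Rh(OH)(cod)]2 in dioxane/H2O to give the racemic silylated flavanone F1. F1 would be resolved by preparative chromatography on a chiral stationary phase into 7 and its (2R)-enantiomer F2. F2 would be racemised with catalytic DBU through reversible opening of ring C and returned to the separation.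

2. Step 3. Allyl transfer through the tertiary terminus, stalling after the first coupling, or attack of the allylzinc reagent at boron may erode the twofold prenylation. The fallback sets out from 3 and comes back at 5, with prenylation before borylation and without palladium. Bromine–lithium exchange on 3 (n-BuLi, THF, −78 °C), then CuBr·SMe2 and prenyl bromide (SN2 allylation of the arylcopper species), would give 1-bromo-2-methoxy-3-(3-methylbut-2-en-1-yl)benzene F3. A second round on F3 would give 2-methoxy-1,3-bis(3-methylbut-2-en-1-yl)benzene F4. The iridium-catalysed C–H borylation of step 2, again directed to the only unhindered C–H, would then convert F4 into 5.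

3. Step 6. Phenoxide formed during desilylation may open ring C and erode C2, or the peri 5-O-silyl group may resist cleavage. The fallback sets out from 1 and comes back at 8, with acyl in place of silyl protection. Ac2O/pyridine would convert 1 into 4-oxo-4H-chromene-5,7-diyl diacetate F5, which is also a better acceptor. The addition of step 5, run with 6 and the preformed, base-free complex [Rh(OH){(S)-MeO-F12-BIPHEP}]2, would give the (2S)-flavanone diacetate F6. Neutral transesterification with NH4OAc in aqueous methanol would release 8.

Further compounds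
F1 | step 5 | rac-2-[4-methoxy-3,5-bis(3-methylbut-2-en-1-yl)phenyl]-5,7-bis{[tri(propan-2-yl)silyl]oxy}-2,3-dihydro-4H-chromen-4-one | COc1c(CC=C(C)C)cc(C2CC(=O)c3c(O[Si](C(C)C)(C(C)C)C(C)C)cc(O[Si](C(C)C)(C(C)C)C(C)C)cc3O2)cc1CC=C(C)C
F2 | step 5 | (2R)-2-[4-methoxy-3,5-bis(3-methylbut-2-en-1-yl)phenyl]-5,7-bis{[tri(propan-2-yl)silyl]oxy}-2,3-dihydro-4H-chromen-4-one | COc1c(CC=C(C)C)cc([C@H]2CC(=O)c3c(O[Si](C(C)C)(C(C)C)C(C)C)cc(O[Si](C(C)C)(C(C)C)C(C)C)cc3O2)cc1CC=C(C)C
F3 | step 3 | 1-bromo-2-methoxy-3-(3-methylbut-2-en-1-yl)benzene | COc1c(Br)cccc1CC=C(C)C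
F4 | step 3 | 2-methoxy-1,3-bis(3-methylbut-2-en-1-yl)benzene | COc1c(CC=C(C)C)cccc1CC=C(C)C
F5 | step 6 | 4-oxo-4H-chromene-5,7-diyl diacetate | O=c1ccoc2cc(OC(C)=O)cc(OC(C)=O)c12
F6 | step 6 | (2S)-2-[4-methoxy-3,5-bis(3-methylbut-2-en-1-yl)phenyl]-4-oxo-3,4-dihydro-2H-chromene-5,7-diyl diacetate | COc1c(CC=C(C)C)cc([C@@H]2CC(=O)c3c(OC(C)=O)cc(OC(C)=O)cc3O2)cc1CC=C(C)C
A1 | direct plan | 2-iodo-3,5-bis(methoxymethoxy)phenol | COCOc1cc(O)c(I)c(OCOC)c1
A2 | direct plan | 5-ethynyl-2-methoxy-1,3-bis(3-methylbut-2-en-1-yl)benzene | C#Cc1cc(CC=C(C)C)c(OC)c(CC=C(C)C)c1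
A3 | direct plan | 5,7-bis(methoxymethoxy)-2-[4-methoxy-3,5-bis(3-methylbut-2-en-1-yl)phenyl]-4H-chromen-4-one | COCOc1cc(OCOC)c2c(c1)oc(-c1cc(CC=C(C)C)c(OC)c(CC=C(C)C)c1)cc2=O
A4 | direct plan | (2S)-5,7-bis(methoxymethoxy)-2-[4-methoxy-3,5-bis(3-methylbut-2-en-1-yl)phenyl]-2,3-dihydro-4H-chromen-4-one | COCOc1cc(OCOC)c2c(c1)O[C@H](c1cc(CC=C(C)C)c(OC)c(CC=C(C)C)c1)CC2=O
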